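## Retrosynthetic overview

1. Ring A–O–ring B fragment 4: SNAr disconnection to 4-fluorobenzaldehyde (3) and 2-methoxy-5-vinylphenol (2), the Wittig product of isovanillin (1).
2. Ring C–O–ring D fragment 8: disconnected at a C–H bond of vanillin (5), not at an aryl halide. Vanillin is oxidatively dearomatized to the o-quinone monoketal 6, 3-bromophenol (7) adds at C2, and loss of MeOH rearomatizes (key step).
3. D–CH2CH2–A bridge: Heck coupling of 8 with 4, hydrogenated in the same pot (via stilbene 9) to dialdehyde 10.
4. B–CH2CH2–C bridge and the only new ring (the 18-membered macrocycle): intramolecular McMurry coupling of 10 to stilbene 11, then hydrogenation to 12.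
5. BBr3 demethylation of 12 gives target 13. All four benzene rings are purchased; the macrocycle is the last ring formed.

Assumption: the SMILES is taken as the definitive structure. It has no stereocentre and no configurationally stable axis, so no stereocontrol is needed.

Ring labels: A = phenol ring with the single OH; B = para-phenylene; C = catechol ring; D = meta-phenylene.

## Route

**Step 1**
Reactants: 1, isovanillin (3-hydroxy-4-methoxybenzaldehyde)
Product: 2, 2-methoxy-5-vinylphenol
Conditions: Ph3PCH3Br (2.5 equiv), t-BuOK (2.6 equiv), THF, 0 °C → rt
Reagents that add atoms: methyltriphenylphosphonium bromide, C[P+](c1ccccc1)(c1ccccc1)c1ccccc1.[Br-] (supplies the =CH2 carbon)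
Why: Wittig methylenation; the extra equivalent of ylide covers the free phenol, as in the vanillin → 4-vinylguaiacol conversion.

**Step 2**
Reactants: 2, 2-methoxy-5-vinylphenol; 3, 4-fluorobenzaldehyde
Product: 4, 4-(2-methoxy-5-vinylphenoxy)benzaldehyde
Conditions: K2CO3, DMF, BHT (cat.), 90 °C
Reagents that add atoms: none
Why: SNAr (addition–elimination through a Meisenheimer complex) of the phenoxide on a fluoride activated by the para-formyl group; the styrene is inert to carbonate and BHT suppresses thermal polymerisation.

**Step 3 (key step; one flask, intermediate 6 not isolated)**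
Reactants: 5, vanillin (4-hydroxy-3-methoxybenzaldehyde); 7, 3-bromophenol
Product: 8, 2-(3-bromophenoxy)-4-hydroxy-3-methoxybenzaldehyde, via 6, 3,3-dimethoxy-4-oxocyclohexa-1,5-diene-1-carbaldehyde
Conditions: PhI(OAc)2 (1.1 equiv), MeOH, 0 °C, 15 min; cold solvent switch to MeCN; 7 (1.5 equiv), Cs2CO3 (3 equiv), −20 → 0 °C; then TFA, CH2Cl2, rt
Reagents that add atoms: methanol, CO (forms the ketal; the OMe kept in 8 is either the original or the solvent-derived one)
Why: Proposed new method: PhI(OAc)2/MeOH converts vanillin into the masked o-benzoquinone 6, in which C2 (vanillin numbering) is both the β-carbon of the enal and the δ-carbon of the dienone, so reversible oxa-Michael addition of the phenoxide should funnel to the C2 adduct (its anion is a vinylogous β-keto-aldehyde enolate, far more stabilised than the simple enolate from attack at C6), and acid then ionises the adjacent ketal and expels MeOH to rearomatize with the aryloxy group between CHO and OMe; the closest known reaction type is the oxidative dearomatization / Michael addition / rearomatization of masked o-benzoquinones and quinone monoketals with thiol, amine, indole and 1,3-dicarbonyl nucleophiles, extended here to a phenoxide.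

**Step 4 (one pot, intermediate 9 not isolated)**
Reactants: 4, 4-(2-methoxy-5-vinylphenoxy)benzaldehyde; 8, 2-(3-bromophenoxy)-4-hydroxy-3-methoxybenzaldehyde
Product: 10, 2-{3-[2-(3-(4-formylphenoxy)-4-methoxyphenyl)ethyl]phenoxy}-4-hydroxy-3-methoxybenzaldehyde, via the (E)-stilbene 9
Conditions: Pd(OAc)2 (5 mol %), P(o-tol)3, Et3N, DMF, 100 °C; then cool, add 10% Pd/C, H2 (1 atm), rt, stop after 1 equiv H2
Reagents that add atoms: none (H2 adds only hydrogen)
Why: Mizoroki–Heck β-arylation of the styrene gives (E)-stilbene 9, and its C=C is hydrogenated in the same pot faster than the two electron-rich aryl aldehydes (tandem Heck–hydrogenation), giving the flexible bibenzyl needed for ring closure.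

**Step 5**
Reactants: 10, the bibenzyl dialdehyde
Product: 11, macrocyclic stilbene: target skeleton with a CH=CH bridge between rings B and C (mainly Z), OMe on ring A, and OMe on the ring C oxygen next to the diaryl ether
Conditions: TiCl4 (20 equiv), Zn (40 equiv), pyridine, THF, reflux; syringe-pump addition of 10 over 20 h (≤2 mM)
Reagents that add atoms: none
Why: intramolecular McMurry reductive carbonyl coupling (titanium pinacolate, then deoxygenation) under high dilution closes the 18-membered ring; the free phenol is carried as its titanium phenoxide with excess reagent, and alkene geometry does not matter because it is hydrogenated next.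

**Step 6**
Reactants: 11, macrocyclic stilbene
Product: 12, the target's ring A / ring C(3-O) dimethyl ether
Conditions: H2 (1 atm), 10% Pd/C, EtOAc–MeOH, rt
Reagents that add atoms: none
Why: catalytic hydrogenation of the stilbene C=C; diaryl ethers and aryl methyl ethers are untouched.

**Step 7**
Reactants: 12, the dimethyl ether
Product: 13, marchantin H (target as drawn)
Conditions: BBr3 (8 equiv), CH2Cl2, −78 °C → rt; then MeOH/H2O
Reagents that add atoms: none
Why: BBr3 Lewis-acid demethylation (bromide SN2 on the boron-activated O–CH3) cleaves both aryl methyl ethers while diaryl ether C–O bonds survive.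

## Compound list

1 | isovanillin (3-hydroxy-4-methoxybenzaldehyde) | COc1ccc(C=O)cc1O | starting material
2 | 2-methoxy-5-vinylphenol | COc1ccc(C=C)cc1O | intermediate
3 | 4-fluorobenzaldehyde | O=Cc1ccc(F)cc1 | starting material
4 | 4-(2-methoxy-5-vinylphenoxy)benzaldehyde | COc1ccc(C=C)cc1Oc1ccc(C=O)cc1 | intermediate
5 | vanillin (4-hydroxy-3-methoxybenzaldehyde) | COc1cc(C=O)ccc1O | starting material
6 | 3,3-dimethoxy-4-oxocyclohexa-1,5-diene-1-carbaldehyde (masked o-benzoquinone of vanillin) | O=CC1=CC(OC)(OC)C(=O)C=C1 | intermediate (not isolated)
7 | 3-bromophenol | Oc1cccc(Br)c1 | starting material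
8 | 2-(3-bromophenoxy)-4-hydroxy-3-methoxybenzaldehyde | COc1c(O)ccc(C=O)c1Oc1cccc(Br)c1 | intermediate
9 | (E)-stilbene dialdehyde from Heck coupling of 4 and 8 | COc1ccc(/C=C/c2cccc(Oc3c(C=O)ccc(O)c3OC)c2)cc1Oc1ccc(C=O)cc1 | intermediate (not isolated)
10 | 2-{3-[2-(3-(4-formylphenoxy)-4-methoxyphenyl)ethyl]phenoxy}-4-hydroxy-3-methoxybenzaldehyde | COc1ccc(CCc2cccc(Oc3c(C=O)ccc(O)c3OC)c2)cc1Oc1ccc(C=O)cc1 | intermediate
11 | macrocyclic (Z)-stilbene, ring A OMe / ring C 3-OMe, 4-OH | COc1ccc2cc1Oc1ccc(cc1)/C=C\c1ccc(O)c(OC)c1Oc1cccc(c1)CC2 | intermediate
12 | marchantin H ring A / ring C(3-O) dimethyl ether | COc1ccc2cc1Oc1ccc(cc1)CCc1ccc(O)c(OC)c1Oc1cccc(c1)CC2 | intermediate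
13 | marchantin H (as drawn) | Oc1ccc2cc1Oc1ccc(cc1)CCc1ccc(O)c(O)c1Oc1cccc(c1)CC2 | target

## Summary

Total step count: 7. Steps 3 and 4 are each run as a single one-flask sequence; counted stage by stage they would be 9 operations.

Longest linear sequence: 6 (steps 1 → 2 → 4 → 5 → 6 → 7; step 3 is a one-step branch from vanillin).

Steps most likely to fail, each with a fallback that changes the approach:

1. **Step 3 (dearomatization / phenoxide addition / rearomatization).** Risks are attack at C6 instead of C2, dimerisation of 6, and loss of ArOH instead of MeOH in the acid stage. Fallback: make the ether by conventional SNAr of 2-fluoro-3,4-dimethoxybenzaldehyde with 7 (K2CO3, DMF). This gives the O-methyl analogue of 8, which runs through steps 4–7 unchanged (BBr3 then removes three methyls).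
2. **Step 5 (McMurry macrocyclization).** Risks are oligomers, pinacols, and interference from the free phenol. Fallback: convert 10 to the bis-styrene by double Wittig methylenation and close the ring by stilbene-forming ring-closing metathesis (Grubbs II, high dilution), then hydrogenate as in step 6.
3. **Step 4 (tandem Heck / hydrogenation).** Risks are aldehyde over-reduction and a sluggish hydrogenation in the Heck medium. Fallback: build the saturated bridge directly by B-alkyl Suzuki–Miyaura coupling. Hydroborate the silyl ether of 2 with 9-BBN, couple it with O-methylated 8, then desilylate and do the SNAr with 3 last.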